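The data were generated by integration from invented constants; the scatter is artificial.

In a one-step world starting material and reagent vanish together, so the surplus of reagent stays constant and the rate integrates in closed form. The logarithm of the fraction of reagent left over the fraction of starting material left, each of its own charge, grows in a straight line with time. I called that logarithm the exposure: a constant, times the charge of starting material, times the surplus equivalents, times time.

| flask | starting material | reagent | remark | time |
|---|---|---|---|---|
| Sunday's | 0.34 mM | 1.2 equiv | run made earlier |  |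
| Saturday's | 0.75 mM | 1.2 equiv | run made earlier |  |
| flask | 0.50 mM | 1.20 equiv |  | 2.5 min |

| run | time / s | target / % | isomer of the product / % | starting material / % |
|---|---|---|---|---|
| Sunday's | 10.0 | 4.6 | 1.9 | 77.1 |
| Sunday's | 12.0 | 6.4 | 2.8 | 73.5 |
| Sunday's | 20.0 | 12.7 | 5.4 | 61.7 |
| Sunday's | 30.0 | 20.5 | 7.2 | 50.1 |
| Sunday's | 50.0 | 31.0 | 10.3 | 35.8 |
| Sunday's | 90.0 | 40.3 | 13.8 | 20.5 |
| Saturday's | 15.0 | 20.4 | 6.2 | 52.0 |
| Saturday's | 30.0 | 38.6 | 9.8 | 32.8 |
| Saturday's | 50.0 | 50.4 | 9.9 | 19.9 |
| Saturday's | 60.0 | 54.8 | 11.8 | 15.6 |
| Saturday's | 80.0 | 59.1 | 11.1 | 11.1 |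
| Saturday's | 90.0 | 59.8 | 10.9 | 9.8 |

(standard deviation of a reading: 0.5 percentage points)

1. ratio of target to isomer of the product at 2.0 s
2. ratio of target to isomer of the product at 2.5 min
3. which of target and isomer of the product there is more of at 2.5 min

- a reading or a percentage of target counts all its forms, free or not

At the last readings the constant came out as 81.5 M⁻¹ s⁻¹ on Sunday's run, higher than 68.9 M⁻¹ s⁻¹ on Saturday's. For a flask charged between them I took the mean, 75.2 M⁻¹ s⁻¹, and named it the pair constant: the slope of the exposure per unit of charge and surplus.

Then I turned the settings by hand. Time: I reckoned the flask's exposure as 0.0150 at 2.0 s and 1.13 at 2.5 min, which in the one-step reckoning leaves 7.39% of the starting material. Charge: it multiplies into the exposure in the same way as time, and Saturday's run, at twice Sunday's charge, had 9.8% left against 20.5% at 90.0 s. Equivalents: 1.20 equiv leaves a surplus of 0.200, so starting material is the limiting reagent. Below one equivalent the exposure turns negative.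

The exposure tells how far a flask has gone, not how it splits. The last ratios of target to isomer were 2.92 on Sunday's run and 5.49 on Saturday's, so I put the flask between them, target ahead. For 2.0 s I held no number of my own.

The forecast gave 2.3 (1.7 to 2.9) at 2.0 s, saying of the early ratio “this is the intrinsic split”, and 3.9 (3.2 to 4.8) at 2.5 min, with target ahead.

The flask gave 5.56 at 2.0 s and 4.94 at 2.5 min, with target ahead, 58.0% against 11.7%.

    starting material + reagent → intermediate + by-product (k = 53.0 M⁻¹ s⁻¹)
    intermediate ⇌ target (K = 0.630, k = 0.180 s⁻¹)
    intermediate ⇌ isomer of the product (K = 2.50, k = 0.0270 s⁻¹)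
    target + by-product → side product (k = 44.0 M⁻¹ s⁻¹)
    starting material ⇌ dormant form (K = 0.910, k = 0.00560 s⁻¹)
    crystals ⇌ target, rate k6*(cs6 - [target]) while solid is left; crystals form when [target] > cs6 (solubility = 0.0110 mM, k = 0.560 s⁻¹)

At 2.50 min the flask held 8.28% as starting material and 12.4% as dormant form, together 20.7%, against my 7.39%. The neighbouring flask with 0.480 equiv of reagent has starting material in surplus, and the same pair constant gives it an exposure of −2.93, from which I reckoned 53.4% of the starting material left. At 2.50 min that flask held 32.8% as starting material and 25.6% as dormant form, together 58.4%, with a ratio of target to isomer of 2.86.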